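**Retrosynthetic overview**
1. Last C–C bond: C4 (ring C, upper unit)–C6 (ring A, lower unit), made by acid ionisation of a benzylated 2,3-trans flavan-4-ol in the presence of tri-O-benzyl-ent-epifisetinidol; global hydrogenolysis ends the route.
2. Ring C of each flavan unit is cut at O1–C8a and C2–C3: an aryl aldehyde plus one common 2-fluoroaryl benzyloxymethyl ketone, joined in one pot by aldol addition (enolate C3 to the aldehyde carbon, the future C2) and SNAr (aldolate oxygen, the future O1, on C8a–F).
3. Enabling feature: C4 of ring C is bonded to C3 and to C4a of ring A, ortho to C8a; as a ketone it acidifies C3–H and activates the C8a–F bond, while the C7 oxygen is meta to C8a and does not shut the SNAr down; the same C4, para to O7, later ionises for the C4–C6 bond.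
4. Absolute configuration: the racemic 2,3-trans flavanones are reduced under dynamic kinetic resolution with the two enantiomers of RuCl(TsDPEN)(p-cymene); the lower unit then loses its C4 oxygen and has C3 inverted (oxidation, hindered hydride) to 2,3-cis.
5. Ring order: rings A and B come from purchased arenes; ring C of the upper unit (step 2), ring C of the lower unit (step 4), union of the two units (step 10).

Key step: step 2

Remark: read from the SMILES, the upper unit is 2,3-trans-3,4-trans (2R,3S,4R; guibourtinidol, 4α-linked) and the lower unit is 2,3-cis (2S,3S; ent-epifisetinidol); compounds 1, 2, 6 and 11 are taken as catalogue chemicals.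

**Step 1**
Reactants: 1 4-(benzyloxy)-1-bromo-2-fluorobenzene; 2 2-(benzyloxy)-N-methoxy-N-methylacetamide
Product: 5 2-(benzyloxy)-1-[4-(benzyloxy)-2-fluorophenyl]ethan-1-one, via arylmagnesium chloride 3 (not isolated), via chloromagnesium hemiaminal 4 (not isolated)
Conditions: iPrMgCl·LiCl, THF, 0 °C → rt; then 2, 0 °C; 1 M HCl
Reagents that add atoms: none
Why: Br/Mg exchange is helped by the ortho fluorine and the aryl Grignard reagent does not eliminate to the aryne at these temperatures, and its addition to the Weinreb amide stops at the chelated tetrahedral adduct, so the ketone appears only on work-up (Weinreb ketone synthesis).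

**Step 2**
Reactants: 5 2-(benzyloxy)-1-[4-(benzyloxy)-2-fluorophenyl]ethan-1-one; 6 4-(benzyloxy)benzaldehyde
Product: 9 racemic 2,3-trans-3,7-bis(benzyloxy)-2-[4-(benzyloxy)phenyl]chroman-4-one, via potassium enolate 7 (not isolated), via potassium aldolate 8 (not isolated)
Conditions: KN(SiMe3)2 (1.0 equiv), THF, −78 °C; 6 (1.0 equiv), −78 °C; then DMF, → 40 °C; AcOH
Reagents that add atoms: none
Why: Proposed new method: the potassium (Z)-enolate 7 of the α-benzyloxy ketone adds through its C3 carbon to the aldehyde carbon (C2–C3 bond), and the oxygen of aldolate 8 then displaces fluoride from the ring carbon ortho to the still intact C4 ketone through a Meisenheimer intermediate (O1–C8a bond); the closest known reaction types are the aldol addition of α-alkoxy aryl ketone enolates and the carbonyl-activated intramolecular SNAr of β-hydroxy ketone alkoxides on 2-fluoroaryl ketones that gives chroman-4-ones, run here as one domino. Ring C closes as a 6-membered ring by exo attack of the alkoxide on the aromatic carbon (addition–elimination); a 5-membered benzofuranone cannot form because the C3 oxygen is capped as its benzyl ether. C2 and C3 are formed as a racemate, and their relative configuration is expected to settle thermodynamically, since C3 epimerises through the enol under the weakly basic end conditions (KF) to the diequatorial 2,3-trans isomer; the absolute configuration is left to step 3. The step needs ring closure to outrun retro-aldol, hydride transfer from aldolate to aldehyde and dehydration. One equivalent of base keeps the aldolate as an alkoxide that cannot leave (no E1cB to the chalcone), one equivalent of aldehyde limits hydride transfer, retro-aldol only returns 7 and 6 to the same manifold, and loss of fluoride is irreversible. The base ends as KF, so the β-aryloxy ketone product is not left in strong base.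

**Step 3**
Reactants: 9 racemic 2,3-trans-3,7-bis(benzyloxy)-2-[4-(benzyloxy)phenyl]chroman-4-one
Product: 10 (2R,3S,4S)-3,7-bis(benzyloxy)-2-[4-(benzyloxy)phenyl]chroman-4-ol
Conditions: RuCl[(R,R)-TsDPEN](p-cymene) (2 mol %), HCO2H/Et3N (1:1), DBU (1 equiv), MeCN, 40 °C
Reagents that add atoms: none
Why: Noyori asymmetric transfer hydrogenation run as a dynamic kinetic resolution, a reaction type known for chroman-4-ones with a C2 stereocentre (racemisation by base-induced retro-oxa-Michael/oxa-Michael) and with a C3 stereocentre (enolisation): the (R,R)-catalyst should take the (2R,3R)-enantiomer of 9 with hydride delivered anti to the C3 benzyloxy group, which fixes C2 (R) and C3 (S by CIP in 10) and gives the 3,4-cis alcohol, whose C4 configuration is erased in step 10.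

**Step 4**
Reactants: 5 2-(benzyloxy)-1-[4-(benzyloxy)-2-fluorophenyl]ethan-1-one; 11 3,4-bis(benzyloxy)benzaldehyde
Product: 14 racemic 2,3-trans-3,7-bis(benzyloxy)-2-[3,4-bis(benzyloxy)phenyl]chroman-4-one, via sodium enolate 12 (not isolated), via sodium aldolate 13 (not isolated)
Conditions: NaN(SiMe3)2 (1.0 equiv), THF, −78 °C; 11 (1.0 equiv), −78 °C; then DMF, → 50 °C; AcOH
Reagents that add atoms: none
Why: Proposed new method: the same aldol/SNAr domino as in step 2 (closest known reaction types: aldol addition of α-alkoxy aryl ketone enolates and carbonyl-activated intramolecular SNAr of β-hydroxy ketone alkoxides to chroman-4-ones), run through the sodium enolate 12 because the more tightly chelated sodium aldolate 13 should hold the less favourable aldol equilibrium with the electron-rich aldehyde 11 on the adduct side until DMF and warming free its oxygen to displace the fluorine ortho to the C4 ketone, with C3 expected to equilibrate through the enol to the racemic 2,3-trans flavanone.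

**Step 5**
Reactants: 14 racemic 2,3-trans-3,7-bis(benzyloxy)-2-[3,4-bis(benzyloxy)phenyl]chroman-4-one
Product: 15 (2S,3R,4R)-3,7-bis(benzyloxy)-2-[3,4-bis(benzyloxy)phenyl]chroman-4-ol
Conditions: RuCl[(S,S)-TsDPEN](p-cymene) (2 mol %), HCO2H/Et3N (1:1), DBU (1 equiv), MeCN, 40 °C
Reagents that add atoms: none
Why: the same dynamic kinetic transfer hydrogenation as in step 3 with the mirror-image catalyst, which should select the (2S,3S)-enantiomer of 14 and so set C2 of the lower unit (S).

**Step 6**
Reactants: 15 (2S,3R,4R)-3,7-bis(benzyloxy)-2-[3,4-bis(benzyloxy)phenyl]chroman-4-ol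
Product: 16 (2S,3R)-2-(3,4-dihydroxyphenyl)chroman-3,7-diol (ent-fisetinidol)
Conditions: H2 (3 bar), Pd/C, EtOH/EtOAc, AcOH (1 %), rt
Reagents that add atoms: none
Why: catalytic hydrogenolysis should cleave the four benzyl ethers and the C4–OH bond, which is benzylic to ring A and para to O7 (the known reduction of flavan-3,4-diols to flavan-3-ols), without touching C2 and C3.

**Step 7**
Reactants: 16 (2S,3R)-2-(3,4-dihydroxyphenyl)chroman-3,7-diol
Product: 17 (2S,3R)-7-(benzyloxy)-2-[3,4-bis(benzyloxy)phenyl]chroman-3-ol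
Conditions: BnBr (3.2 equiv), K2CO3, DMF, 0 °C → rt
Reagents that add atoms: benzyl bromide, BrCc1ccccc1
Why: Williamson etherification in which K2CO3 deprotonates only the three phenols, so the secondary C3–OH stays free for the inversion.

**Step 8**
Reactants: 17 (2S,3R)-7-(benzyloxy)-2-[3,4-bis(benzyloxy)phenyl]chroman-3-ol
Product: 18 (2S)-7-(benzyloxy)-2-[3,4-bis(benzyloxy)phenyl]chroman-3-one
Conditions: Dess–Martin periodinane, CH2Cl2, rt
Reagents that add atoms: none
Why: Dess–Martin oxidation is fast and close to neutral, so the C2–H between the new ketone, O1 and ring B should not enolise, as is known for benzylated flavan-3-ols.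

**Step 9**
Reactants: 18 (2S)-7-(benzyloxy)-2-[3,4-bis(benzyloxy)phenyl]chroman-3-one
Product: 19 (2S,3S)-7-(benzyloxy)-2-[3,4-bis(benzyloxy)phenyl]chroman-3-ol (tri-O-benzyl-ent-epifisetinidol)
Conditions: LiBH(s-Bu)3, THF, −78 °C; then H2O
Reagents that add atoms: none
Why: the hindered borohydride should attack the C3 carbonyl from the face away from the C2 aryl group, which sets C3 (S) with the hydroxyl cis to the aryl group (the known trans-to-cis inversion of benzylated flavan-3-ols by oxidation and reduction).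

**Step 10**
Reactants: 10 (2R,3S,4S)-3,7-bis(benzyloxy)-2-[4-(benzyloxy)phenyl]chroman-4-ol; 19 (2S,3S)-7-(benzyloxy)-2-[3,4-bis(benzyloxy)phenyl]chroman-3-ol
Product: 20 hexa-O-benzyl guibourtinidol-(4α→6)-ent-epifisetinidol
Conditions: Me3SiOTf (0.2 equiv), 19 (3 equiv), CH2Cl2, 4 Å MS, −78 → −30 °C
Reagents that add atoms: none
Why: acid ionisation of the C4–OH of 10 gives a flavan-4-yl cation stabilised by O7 (para) and O1 (ortho), which C6 of 19 (para to O1, ortho to O7, less hindered than C8 between two oxygens) should attack in a Friedel–Crafts reaction on the face anti to the C3 benzyloxy group, setting C4 with its aryl group trans to C3–O and cis to the C2 aryl group (the known flavan-4-ol/flavan-3-ol condensation), while the excess of 19 limits self-condensation of 10.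

**Step 11**
Reactants: 20 hexa-O-benzyl guibourtinidol-(4α→6)-ent-epifisetinidol
Product: 21 (2R,3S,4R)-4-[(2S,3S)-2-(3,4-dihydroxyphenyl)-3,7-dihydroxychroman-6-yl]-2-(4-hydroxyphenyl)chroman-3,7-diol
Conditions: H2 (1 bar), Pd(OH)2/C, THF/MeOH, rt
Reagents that add atoms: none
Why: hydrogenolysis of the six benzyl ethers, under which the diaryl-substituted C4–C6 bond and the ring C ethers of flavan-3-ols are expected to survive.

**Compound list**
1 | 4-(benzyloxy)-1-bromo-2-fluorobenzene | Fc1cc(OCc2ccccc2)ccc1Br | starting material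
2 | 2-(benzyloxy)-N-methoxy-N-methylacetamide | CON(C)C(=O)COCc1ccccc1 | starting material
3 | [4-(benzyloxy)-2-fluorophenyl]magnesium chloride (not isolated) | Fc1cc(OCc2ccccc2)ccc1[Mg]Cl | intermediate
4 | chloromagnesium 2-(benzyloxy)-1-[4-(benzyloxy)-2-fluorophenyl]-1-[methoxy(methyl)amino]ethan-1-olate (not isolated) | CON(C)C(O[Mg]Cl)(COCc1ccccc1)c1ccc(OCc2ccccc2)cc1F | intermediate
5 | 2-(benzyloxy)-1-[4-(benzyloxy)-2-fluorophenyl]ethan-1-one | O=C(COCc1ccccc1)c1ccc(OCc2ccccc2)cc1F | intermediate
6 | 4-(benzyloxy)benzaldehyde | O=Cc1ccc(OCc2ccccc2)cc1 | starting material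
7 | potassium (Z)-2-(benzyloxy)-1-[4-(benzyloxy)-2-fluorophenyl]ethen-1-olate (not isolated) | [K+].[O-]/C(=C\OCc1ccccc1)c1ccc(OCc2ccccc2)cc1F | intermediate
8 | potassium 2-(benzyloxy)-3-[4-(benzyloxy)-2-fluorophenyl]-1-[4-(benzyloxy)phenyl]-3-oxopropan-1-olate (not isolated; racemic syn/anti mixture, stereocentres not defined) | [K+].[O-]C(c1ccc(OCc2ccccc2)cc1)C(OCc1ccccc1)C(=O)c1ccc(OCc2ccccc2)cc1F | intermediate
9 | racemic 2,3-trans-3,7-bis(benzyloxy)-2-[4-(benzyloxy)phenyl]chroman-4-one ((2R,3R) and (2S,3S) in equal amounts; SMILES shows (2R,3R)) | C(c1ccccc1)Oc1ccc([C@H]2Oc3cc(OCc4ccccc4)ccc3C(=O)[C@@H]2OCc2ccccc2)cc1 | intermediate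
10 | (2R,3S,4S)-3,7-bis(benzyloxy)-2-[4-(benzyloxy)phenyl]chroman-4-ol (2,3-trans-3,4-cis) | C(c1ccccc1)Oc1ccc([C@H]2Oc3cc(OCc4ccccc4)ccc3[C@H](O)[C@@H]2OCc2ccccc2)cc1 | intermediate
11 | 3,4-bis(benzyloxy)benzaldehyde | O=Cc1ccc(OCc2ccccc2)c(OCc2ccccc2)c1 | starting material
12 | sodium (Z)-2-(benzyloxy)-1-[4-(benzyloxy)-2-fluorophenyl]ethen-1-olate (not isolated) | [Na+].[O-]/C(=C\OCc1ccccc1)c1ccc(OCc2ccccc2)cc1F | intermediate
13 | sodium 2-(benzyloxy)-3-[4-(benzyloxy)-2-fluorophenyl]-1-[3,4-bis(benzyloxy)phenyl]-3-oxopropan-1-olate (not isolated; racemic syn/anti mixture, stereocentres not defined) | [Na+].[O-]C(c1ccc(OCc2ccccc2)c(OCc2ccccc2)c1)C(OCc1ccccc1)C(=O)c1ccc(OCc2ccccc2)cc1F | intermediate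
14 | racemic 2,3-trans-3,7-bis(benzyloxy)-2-[3,4-bis(benzyloxy)phenyl]chroman-4-one ((2R,3R) and (2S,3S) in equal amounts; SMILES shows (2S,3S)) | C(c1ccccc1)Oc1ccc([C@@H]2Oc3cc(OCc4ccccc4)ccc3C(=O)[C@H]2OCc2ccccc2)cc1OCc1ccccc1 | intermediate
15 | (2S,3R,4R)-3,7-bis(benzyloxy)-2-[3,4-bis(benzyloxy)phenyl]chroman-4-ol (2,3-trans-3,4-cis) | C(c1ccccc1)Oc1ccc([C@@H]2Oc3cc(OCc4ccccc4)ccc3[C@@H](O)[C@H]2OCc2ccccc2)cc1OCc1ccccc1 | intermediate
16 | (2S,3R)-2-(3,4-dihydroxyphenyl)chroman-3,7-diol (ent-fisetinidol) | Oc1ccc([C@@H]2Oc3cc(O)ccc3C[C@H]2O)cc1O | intermediate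
17 | (2S,3R)-7-(benzyloxy)-2-[3,4-bis(benzyloxy)phenyl]chroman-3-ol | C(c1ccccc1)Oc1ccc([C@@H]2Oc3cc(OCc4ccccc4)ccc3C[C@H]2O)cc1OCc1ccccc1 | intermediate
18 | (2S)-7-(benzyloxy)-2-[3,4-bis(benzyloxy)phenyl]chroman-3-one | C(c1ccccc1)Oc1ccc([C@@H]2Oc3cc(OCc4ccccc4)ccc3CC2=O)cc1OCc1ccccc1 | intermediate
19 | (2S,3S)-7-(benzyloxy)-2-[3,4-bis(benzyloxy)phenyl]chroman-3-ol (2,3-cis; tri-O-benzyl-ent-epifisetinidol) | C(c1ccccc1)Oc1ccc([C@@H]2Oc3cc(OCc4ccccc4)ccc3C[C@@H]2O)cc1OCc1ccccc1 | intermediate
20 | hexa-O-benzyl guibourtinidol-(4α→6)-ent-epifisetinidol: (2R,3S)-3,7-bis(benzyloxy)-2-[4-(benzyloxy)phenyl]chroman carrying at C4, trans to the C3 benzyloxy group, the 6-yl residue of (2S,3S)-7-(benzyloxy)-2-[3,4-bis(benzyloxy)phenyl]chroman-3-ol | C(c1ccccc1)Oc1ccc([C@H]2Oc3cc(OCc4ccccc4)ccc3[C@@H](c3cc4c(cc3OCc3ccccc3)O[C@@H](c3ccc(OCc5ccccc5)c(OCc5ccccc5)c3)[C@@H](O)C4)[C@@H]2OCc2ccccc2)cc1 | intermediate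
21 | (2R,3S,4R)-4-[(2S,3S)-2-(3,4-dihydroxyphenyl)-3,7-dihydroxychroman-6-yl]-2-(4-hydroxyphenyl)chroman-3,7-diol (guibourtinidol-(4α→6)-ent-epifisetinidol) | Oc1ccc([C@H]2Oc3cc(O)ccc3[C@@H](c3cc4c(cc3O)O[C@@H](c3ccc(O)c(O)c3)[C@@H](O)C4)[C@@H]2O)cc1 | target

**Step count and risks**
Total steps: 11. Longest linear sequence: 9 steps (steps 1, 4, 5, 6, 7, 8, 9, 10, 11).

Steps most likely to fail:

1. Step 2 (Proposed new method). Ring closure may be slower than reversal of the aldol addition, so that hydride transfer between aldolate and aldehyde or rearrangement of the α-benzyloxy enolate drains the material before fluoride is displaced. Fallback, from 5 and 6 back to 9, with the ring closed by the classical oxa-Michael route (O1–C2 formed last): hydroxide displaces the activated fluoride of 5 (KOH, DMSO/H2O, 60 °C) to give 2-(benzyloxy)-1-[4-(benzyloxy)-2-hydroxyphenyl]ethan-1-one F1. Claisen–Schmidt condensation of F1 with 6 (KOH, EtOH, rt) gives (Z)-2-(benzyloxy)-1-[4-(benzyloxy)-2-hydroxyphenyl]-3-[4-(benzyloxy)phenyl]prop-2-en-1-one F2, and cyclisation of F2 (NaOAc, EtOH, reflux) should return the thermodynamic 2,3-trans flavanone 9.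

2. Step 4 (Proposed new method). With the more electron-rich and more hindered aldehyde 11 the aldol equilibrium lies further back, and the sodium aldolate is a weaker SNAr nucleophile than the potassium one, so cyclisation may stall and the side reactions named for step 2 may take over. Fallback, from 5 and 11 back to 14: the 2-hydroxy ketone 2-(benzyloxy)-1-[4-(benzyloxy)-2-hydroxyphenyl]ethan-1-one F1, made from 5 as described above, is condensed with 11 (KOH, EtOH, rt) to (Z)-2-(benzyloxy)-1-[4-(benzyloxy)-2-hydroxyphenyl]-3-[3,4-bis(benzyloxy)phenyl]prop-2-en-1-one F3, which is closed by oxa-Michael addition (NaOAc, EtOH, reflux) to 14.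

3. Step 3. Racemisation through ring opening may be slower than reduction of the slow-reacting enantiomer, or catalyst and substrate preferences may not reinforce each other, so that the reduction stops as a plain kinetic resolution or gives diastereomer mixtures. Fallback, from 9 back to 20, with the enantiopure lower unit used as resolving partner: NaBH4 (MeOH/THF, 0 °C) reduces 9 to racemic 2,3-trans-3,4-trans-3,7-bis(benzyloxy)-2-[4-(benzyloxy)phenyl]chroman-4-ol F4. F4 is condensed with 19 under the conditions of step 10, and 20 is separated by chromatography from the hexa-O-benzyl dimer with the mirror-image (2S,3R) upper unit F5; the route continues from 20.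

**Further compounds**
F1 | step 2 | 2-(benzyloxy)-1-[4-(benzyloxy)-2-hydroxyphenyl]ethan-1-one | O=C(COCc1ccccc1)c1ccc(OCc2ccccc2)cc1O
F2 | step 2 | (Z)-2-(benzyloxy)-1-[4-(benzyloxy)-2-hydroxyphenyl]-3-[4-(benzyloxy)phenyl]prop-2-en-1-one | O=C(/C(OCc1ccccc1)=C/c1ccc(OCc2ccccc2)cc1)c1ccc(OCc2ccccc2)cc1O
F3 | step 4 | (Z)-2-(benzyloxy)-1-[4-(benzyloxy)-2-hydroxyphenyl]-3-[3,4-bis(benzyloxy)phenyl]prop-2-en-1-one | O=C(/C(OCc1ccccc1)=C/c1ccc(OCc2ccccc2)c(OCc2ccccc2)c1)c1ccc(OCc2ccccc2)cc1O
F4 | step 3 | racemic 2,3-trans-3,4-trans-3,7-bis(benzyloxy)-2-[4-(benzyloxy)phenyl]chroman-4-ol (SMILES shows (2R,3S,4R)) | C(c1ccccc1)Oc1ccc([C@H]2Oc3cc(OCc4ccccc4)ccc3[C@@H](O)[C@@H]2OCc2ccccc2)cc1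
F5 | step 3 | hexa-O-benzyl dimer with the mirror-image (2S,3R) upper unit (diastereomer of 20; C4 aryl trans to the C3 benzyloxy group; (2S,3S) lower unit) | C(c1ccccc1)Oc1ccc([C@@H]2Oc3cc(OCc4ccccc4)ccc3[C@H](c3cc4c(cc3OCc3ccccc3)O[C@@H](c3ccc(OCc5ccccc5)c(OCc5ccccc5)c3)[C@@H](O)C4)[C@H]2OCc2ccccc2)cc1
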